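(The readings are simulated for an exercise, noise included.)

The solid substrate goes in undissolved, so I first looked at what its charge does to product.

| flask | solid substrate | remark | time |
|---|---|---|---|
| autumn | 0.10 M | run made earlier |  |
| spring | 0.15 M | run made earlier |  |
| flask | 0.20 M |  | 40 min |

| autumn: time / min | autumn: product / % | spring: time / min | spring: product / % |
|---|---|---|---|
| 4.00 | 0.9 | 4.00 | 1.6 |
| 12.0 | 12.7 | 12.0 | 9.7 |
| 20.0 | 23.1 | 20.0 | 15.0 |
| 30.0 | 34.1 | 30.0 | 22.1 |

(standard deviation of a reading: 1 percentage point)

- given per volume of solution although it is solid: solid substrate
- the analysis behind the earlier runs scatters by 1 percentage point, standard deviation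
- steps that have been proposed: starting material -> intermediate A; starting material <-> intermediate B; starting material -> product; solid substrate <-> starting material; intermediate A -> product
- at the start none of the solid substrate is in solution

1. product at 40 min, in percent of the solid substrate charged
2. the change that raises the amount of product at 40 min, in percent of the solid substrate charged most ("none" if none brings more than 2 percentage points) (green / ochre / none)
3. amount of product at 40 min, in percent of the solid substrate charged, after ochre

- green: doubling the solubility of the solid substrate, all else as stated
- ochre: doubling the dissolution coefficient of the solid substrate, all else as stated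

I rescaled the last readings to the charge of the flask, and the autumn run gave 17.1% and the spring run 16.6%. So product in solution-volume terms ignored the charge, a pseudo-zero-order course. Rescaled the same way, the two runs climbed 0.00594 min⁻¹ and 0.00517 min⁻¹ between 12.0 min and 30.0 min. Their mean, 0.00556 min⁻¹, is the flask's gain, the fraction of its charge becoming product per minute.

But the asked time lies past the readings, so I reckoned that stretch as a correction. The mean last reading, 16.8%, plus 5.6 percentage points gave me 22.4%.

The rescaled readings at 4.00 min lay under that line by a lag of 2.52 min, short beside 40 min. At that gain the lag was worth 1.4 points, but the readings did not show how much of it belonged to dissolution and how much to the intermediates, so I set no figure on ochre and chose green, which raises the dissolved level itself.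

The forecast gave 22.5% (20.5% to 24.5%), green as best, and 26% after ochre, holding that “the rate does not depend on the solid charged”.

The flask gave 23.0%, and green was best, adding 23 points against 0.75 points for ochre, which reached 23.8%.

    starting material → intermediate A (k = 0.0970 min⁻¹)
    starting material ⇌ intermediate B (K = 6.10, k = 0.0130 min⁻¹)
    starting material → product (k = 0.0190 min⁻¹)
    solid substrate ⇌ starting material, rate k4*(cs4 - [starting material]) while solid is left; crystals form when [starting material] > cs4 (solubility = 11.0 mM, k = 2.30 min⁻¹)
    intermediate A → product (k = 0.570 min⁻¹)

Between 20.0 min and 40.0 min this flask gained 0.00604 min⁻¹, with starting material at 5.21% at both ends. A neighbouring flask, with the same charge but read at 25 min, lies inside the readings, so I stepped back from 16.8% by the gain of 0.00556 min⁻¹ over 5.00 min, which gave 14.0%. That neighbouring flask held 14.0% of product.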